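The depside is cut at its aryl ester into a protected ring A acid and a ring B phenol, and ring B is then built from acyclic pieces. Ring B has meta oxygens at C2' and C4' on either side of C3'-H. C4' can therefore begin as a ketene carbonyl carbon, and C3'-C2' as the two carbons of a silyl ynol ether. In one photochemical operation, an acyclic benzyl 2-diazo-3-oxo ester carrying a 1-propylvinyl ketone (future C1', C4', C6', C5') and (triisopropylsilyloxy)acetylene give the complete benzoate ring. The C4' hydroxyl emerges free for acylation and the C2' oxygen silylated, so the two phenols need no later differentiation.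

Key step: step 5

Locants: unprimed for ring A (C1 acyl carbon, C2 OH, C4 OMe, C6 2-oxopentyl), primed for ring B (C1' carboxyl-bearing carbon, C2' OH, C4' depside oxygen, C6' propyl). The target has no stereocentre.
Assumption: the unsubstituted lithium ynolate is taken to be silylated on oxygen by the bulky chlorosilane, as its carbon-substituted homologues are.

Step 1
Reactants: 1 pentanal
Product: 2 2-methylidenepentanal
Conditions: 37% aq. HCHO, pyrrolidine (10 mol %), EtCO2H (10 mol %), iPrOH, 45 °C
Reagents that add atoms: formaldehyde, C=O
Why: Amine-catalysed Mannich condensation with formaldehyde and loss of the amine (α-methylenation of an aldehyde) is a routine way to 2-alkylacroleins, and the enal lets the diazo ester be attached by carbonyl addition instead of acylation with an enoyl chloride, where dipolar cycloaddition to the acrylic double bond and attack of HCl on the diazo group would compete.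

Step 2
Reactants: 2 2-methylidenepentanal; 3 benzyl diazoacetate
Product: 4 benzyl 2-diazo-3-hydroxy-4-methylideneheptanoate (racemic)
Conditions: LiN(iPr)2, THF, -78 °C; then 2; AcOH quench at -78 °C
Reagents that add atoms: none
Why: Aldol-type 1,2-addition of deprotonated 3 to an aldehyde is fast at -78 °C and spares the diazo group and the 1,1-disubstituted alkene; the new carbinol centre C3 forms as a racemate, which does not matter because step 3 turns it into a carbonyl carbon.

Step 3
Reactants: 4 benzyl 2-diazo-3-hydroxy-4-methylideneheptanoate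
Product: 5 benzyl 2-diazo-4-methylidene-3-oxoheptanoate
Conditions: IBX (2-iodoxybenzoic acid), DMSO, rt, in the dark
Reagents that add atoms: none
Why: Oxidation of α-diazo-β-hydroxy esters to α-diazo-β-keto esters with hypervalent iodine oxidants is established, is neutral enough for the acid-sensitive diazo group, and is helped here by the allylic nature of the alcohol.

Step 4
Reactants: 6 3-phenylisoxazole; 7 chlorotriisopropylsilane
Product: 9 (triisopropylsilyloxy)acetylene, via lithium ethynolate 8 (not isolated)
Conditions: n-BuLi (1.0 equiv), THF, -78 to 0 °C; then 7, -78 °C to rt; distillation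
Reagents that add atoms: none
Why: Deprotonation of a 3-arylisoxazole at C5 triggers the known fragmentation into the aryl nitrile and a lithium ynolate, and the known O-silylation of lithium ynolates by bulky silyl chlorides (small ones silylate carbon and give silylketenes) should then deliver the silyl ynol ether.

Step 5
Reactants: 5 benzyl 2-diazo-4-methylidene-3-oxoheptanoate; 9 (triisopropylsilyloxy)acetylene
Product: 14 benzyl 4-hydroxy-6-propyl-2-(triisopropylsilyloxy)benzoate, via vinylketene 10 (not isolated), via alkenylcyclobutenone 11 (not isolated), via dienylketene 12 (not isolated), via cyclohexadienone 13 (not isolated)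
Conditions: 9 (2.5 equiv), degassed ClCH2CH2Cl, hν (254 nm, quartz, low-pressure mercury lamps), 25 °C; then 80 °C
Reagents that add atoms: none
Why: Proposed new method: light expels N2 from 5 and the alkenyl group shifts from the ketone carbon to the diazo carbon (Wolff rearrangement) to give ester-substituted vinylketene 10, whose strongly electrophilic carbonyl carbon (future C4') is attacked by the unsubstituted, nucleophilic carbon of 9 (C3'), after which the silyloxy carbon (C2') closes on the ester-bearing carbon (C1') in a stepwise [2+2] to cyclobutenone 11. Reversible conrotatory four-electron opening of 11 (by light or at 80 °C) gives dienylketene 12, and only the isomer with the alkenyl group turned towards the ketene can continue, by a disrotatory six-electron electrocyclisation that forms C4'-C5' and closes the one lasting six-membered ring, with enolisation of dienone 13 making the sequence irreversible. The closest known reaction type is the Danheiser benzannulation of α,β-unsaturated α-diazo ketones with silyl ynol ethers, which gives resorcinol monosilyl ethers by the same cascade, and the new element is the second acceptor on the diazo carbon, that is, a 2-diazo-3-oxo ester as ketene source. No stereocentre remains in 14, since the quaternary carbon of 11 is only transient. Three selectivities are needed: migration of the alkenyl and not the benzyloxy group, which rests on the much higher migratory aptitude of sp2 carbon over alkoxy in photochemical Wolff reactions; the alkyne orientation, which the strong polarisation of the ynol ether secures; and [2+2] across the ketene C=C in preference to [4+2] through the ester carbonyl or through the vinylketene diene, the latter of which would exchange the free and the silylated oxygen. Excess 9 and the low stationary ketene concentration under irradiation should also limit acylation of the product phenol by 10.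

Step 6
Reactants: 15 methyl 2,4-dihydroxy-6-methylbenzoate
Product: 16 methyl 2-hydroxy-4-methoxy-6-methylbenzoate
Conditions: MeI (1.05 equiv), K2CO3 (1.0 equiv), acetone, reflux
Reagents that add atoms: iodomethane, CI
Why: Williamson etherification is selective for the C4 hydroxyl because the C2 hydroxyl is hydrogen-bonded to the ester carbonyl and is less acidic and less nucleophilic when only one equivalent of base and iodomethane is offered.

Step 7
Reactants: 16 methyl 2-hydroxy-4-methoxy-6-methylbenzoate
Product: 17 methyl 2-(benzyloxy)-4-methoxy-6-methylbenzoate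
Conditions: BnBr, K2CO3, DMF, 60 °C
Reagents that add atoms: benzyl bromide, BrCc1ccccc1
Why: Forcing Williamson conditions (dipolar solvent, heat) alkylate the remaining chelated phenol, and benzyl is chosen so that it leaves together with the benzyl ester in the last step.

Step 8
Reactants: 17 methyl 2-(benzyloxy)-4-methoxy-6-methylbenzoate; 18 N-methoxy-N-methylbutanamide
Product: 19 methyl 2-(benzyloxy)-4-methoxy-6-(2-oxopentyl)benzoate
Conditions: LiN(iPr)2 (1.2 equiv), THF, -78 °C; then 18; AcOH quench
Reagents that add atoms: none
Why: Lateral lithiation of an ortho-toluate gives an ester-stabilised benzylic anion that adds to the Weinreb amide, and the chelated tetrahedral adduct lasts until the quench, which prevents over-addition and enolate-driven closure onto the neighbouring ester.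

Step 9
Reactants: 19 methyl 2-(benzyloxy)-4-methoxy-6-(2-oxopentyl)benzoate
Product: 20 methyl 2-(benzyloxy)-4-methoxy-6-[(2-propyl-1,3-dioxolan-2-yl)methyl]benzoate
Conditions: Me3SiOCH2CH2OSiMe3, Me3SiOTf (5 mol %), CH2Cl2, -78 to -20 °C; pyridine quench
Reagents that add atoms: 1,2-bis(trimethylsilyloxy)ethane, C[Si](C)(C)OCCO[Si](C)(C)C
Why: Noyori ketalisation runs aprotically at low temperature, driven by formation of the Si-O-Si bond, so the benzyl ketone is masked without the hot protic acid that could close it onto the ortho ester to an isocoumarin.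

Step 10
Reactants: 20 methyl 2-(benzyloxy)-4-methoxy-6-[(2-propyl-1,3-dioxolan-2-yl)methyl]benzoate
Product: 21 2-(benzyloxy)-4-methoxy-6-[(2-propyl-1,3-dioxolan-2-yl)methyl]benzoic acid
Conditions: KOH, DMSO-H2O, 90 °C; then cold 1 M HCl to pH 4
Reagents that add atoms: potassium hydroxide, [K+].[OH-]
Why: Saponification of the doubly ortho-substituted methyl ester needs hot hydroxide in a dipolar aprotic medium, to which the ketal, the benzyl ether and the methyl ether are inert, and brief cold acidification frees the acid without touching the ketal.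

Step 11
Reactants: 14 benzyl 4-hydroxy-6-propyl-2-(triisopropylsilyloxy)benzoate; 21 2-(benzyloxy)-4-methoxy-6-[(2-propyl-1,3-dioxolan-2-yl)methyl]benzoic acid
Product: 22 benzyl 4-({2-(benzyloxy)-4-methoxy-6-[(2-propyl-1,3-dioxolan-2-yl)methyl]benzoyl}oxy)-6-propyl-2-(triisopropylsilyloxy)benzoate
Conditions: DCC, DMAP (cat.), CH2Cl2, 0 °C to rt
Reagents that add atoms: none
Why: Steglich esterification joins the acid to the only free hydroxyl of 14, which is unhindered (C3'-H and C5'-H as neighbours), while the masked ketone cannot divert the activated acid into an isocoumarin.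

Step 12
Reactants: 22 benzyl 4-({2-(benzyloxy)-4-methoxy-6-[(2-propyl-1,3-dioxolan-2-yl)methyl]benzoyl}oxy)-6-propyl-2-(triisopropylsilyloxy)benzoate
Product: 24 benzyl 4-{[2-(benzyloxy)-4-methoxy-6-(2-oxopentyl)benzoyl]oxy}-2-hydroxy-6-propylbenzoate, via desilylated ketal depside 23 (not isolated)
Conditions: Bu4NF, AcOH, THF, 0 °C; then 1 M aq. HCl, rt
Reagents that add atoms: water, O
Why: Fluoride cleaves the aryl silyl ether through the strong Si-F bond while acetic acid keeps the liberated phenoxide from attacking the depside ester, and dilute aqueous acid then hydrolyses the dialkyl ketal through its oxocarbenium ion much faster than either ester.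

Step 13
Reactants: 24 benzyl 4-{[2-(benzyloxy)-4-methoxy-6-(2-oxopentyl)benzoyl]oxy}-2-hydroxy-6-propylbenzoate
Product: 25 2-hydroxy-4-{[2-hydroxy-4-methoxy-6-(2-oxopentyl)benzoyl]oxy}-6-propylbenzoic acid (CNP0187582.0)
Conditions: H2 (1 atm), 10% Pd/C, EtOAc, rt
Reagents that add atoms: none
Why: Catalytic hydrogenolysis cleaves the two benzylic C-O bonds (ether on ring A, ester on ring B) under neutral conditions that leave the aryl ester, the aliphatic ketone and both arenes unchanged.

Compound list
1 | pentanal | CCCCC=O | starting material
2 | 2-methylidenepentanal | CCCC(=C)C=O | intermediate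
3 | benzyl diazoacetate | [N-]=[N+]=CC(=O)OCc1ccccc1 | starting material
4 | benzyl 2-diazo-3-hydroxy-4-methylideneheptanoate (racemic) | CCCC(=C)C(O)C(=[N+]=[N-])C(=O)OCc1ccccc1 | intermediate
5 | benzyl 2-diazo-4-methylidene-3-oxoheptanoate | CCCC(=C)C(=O)C(=[N+]=[N-])C(=O)OCc1ccccc1 | intermediate
6 | 3-phenylisoxazole | c1ccc(-c2ccon2)cc1 | starting material
7 | chlorotriisopropylsilane | CC(C)[Si](Cl)(C(C)C)C(C)C | starting material
8 | lithium ethynolate (not isolated) | [Li+].[O-]C#C | intermediate
9 | (triisopropylsilyloxy)acetylene | C#CO[Si](C(C)C)(C(C)C)C(C)C | intermediate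
10 | benzyl 3-methylidene-2-(oxomethylidene)hexanoate, the vinylketene (not isolated) | CCCC(=C)C(=C=O)C(=O)OCc1ccccc1 | intermediate
11 | benzyl 4-oxo-1-(pent-1-en-2-yl)-2-(triisopropylsilyloxy)cyclobut-2-ene-1-carboxylate (racemic, not isolated) | CCCC(=C)C1(C(=O)OCc2ccccc2)C(=O)C=C1O[Si](C(C)C)(C(C)C)C(C)C | intermediate
12 | benzyl (2Z)-5-oxo-2-(pent-1-en-2-yl)-3-(triisopropylsilyloxy)penta-2,4-dienoate, the dienylketene (not isolated) | O=C=C/C(O[Si](C(C)C)(C(C)C)C(C)C)=C(\C(=C)CCC)C(=O)OCc1ccccc1 | intermediate
13 | benzyl 4-oxo-2-propyl-6-(triisopropylsilyloxy)cyclohexa-1,5-diene-1-carboxylate (not isolated) | O=C1C=C(O[Si](C(C)C)(C(C)C)C(C)C)C(C(=O)OCc2ccccc2)=C(CCC)C1 | intermediate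
14 | benzyl 4-hydroxy-6-propyl-2-(triisopropylsilyloxy)benzoate | CCCc1cc(O)cc(O[Si](C(C)C)(C(C)C)C(C)C)c1C(=O)OCc1ccccc1 | intermediate
15 | methyl 2,4-dihydroxy-6-methylbenzoate | COC(=O)c1c(C)cc(O)cc1O | starting material
16 | methyl 2-hydroxy-4-methoxy-6-methylbenzoate | COC(=O)c1c(C)cc(OC)cc1O | intermediate
17 | methyl 2-(benzyloxy)-4-methoxy-6-methylbenzoate | COC(=O)c1c(C)cc(OC)cc1OCc1ccccc1 | intermediate
18 | N-methoxy-N-methylbutanamide | CCCC(=O)N(C)OC | starting material
19 | methyl 2-(benzyloxy)-4-methoxy-6-(2-oxopentyl)benzoate | CCCC(=O)Cc1cc(OC)cc(OCc2ccccc2)c1C(=O)OC | intermediate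
20 | methyl 2-(benzyloxy)-4-methoxy-6-[(2-propyl-1,3-dioxolan-2-yl)methyl]benzoate | CCCC1(Cc2cc(OC)cc(OCc3ccccc3)c2C(=O)OC)OCCO1 | intermediate
21 | 2-(benzyloxy)-4-methoxy-6-[(2-propyl-1,3-dioxolan-2-yl)methyl]benzoic acid | CCCC1(Cc2cc(OC)cc(OCc3ccccc3)c2C(=O)O)OCCO1 | intermediate
22 | benzyl 4-({2-(benzyloxy)-4-methoxy-6-[(2-propyl-1,3-dioxolan-2-yl)methyl]benzoyl}oxy)-6-propyl-2-(triisopropylsilyloxy)benzoate | CCCC1(Cc2cc(OC)cc(OCc3ccccc3)c2C(=O)Oc2cc(O[Si](C(C)C)(C(C)C)C(C)C)c(C(=O)OCc3ccccc3)c(CCC)c2)OCCO1 | intermediate
23 | benzyl 4-({2-(benzyloxy)-4-methoxy-6-[(2-propyl-1,3-dioxolan-2-yl)methyl]benzoyl}oxy)-2-hydroxy-6-propylbenzoate (not isolated) | CCCC1(Cc2cc(OC)cc(OCc3ccccc3)c2C(=O)Oc2cc(O)c(C(=O)OCc3ccccc3)c(CCC)c2)OCCO1 | intermediate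
24 | benzyl 4-{[2-(benzyloxy)-4-methoxy-6-(2-oxopentyl)benzoyl]oxy}-2-hydroxy-6-propylbenzoate | CCCC(=O)Cc1cc(OC)cc(OCc2ccccc2)c1C(=O)Oc1cc(O)c(C(=O)OCc2ccccc2)c(CCC)c1 | intermediate
25 | 2-hydroxy-4-{[2-hydroxy-4-methoxy-6-(2-oxopentyl)benzoyl]oxy}-6-propylbenzoic acid (CNP0187582.0) | CCCC(=O)Cc1cc(OC)cc(O)c1C(=O)Oc1cc(O)c(C(=O)O)c(CCC)c1 | target

Total step count: 13.
Longest linear sequence: 8 steps (15, 16, 17, 19, 20, 21, 22, 24, 25; steps 6 to 13). The ring B line reaches the target in 7 steps.

Steps most likely to fail

1. Step 5.
- The zwitterion formed from the ketene and the ynol ether may be captured through the ester carbonyl oxygen instead of through carbon.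
- The ester, and not the alkenyl group, may turn inward during the four-electron opening and be lost to an oxa-electrocyclisation.
- The electrophilic ketene may acylate the phenol as it forms.
- Fallback (known chemistry): it sets out from acid 21 and comes back to the route at 23. Ring B is not built but taken from commercial 5-propylbenzene-1,3-diol. This is carboxylated ortho to a hydroxyl with MeOMgOCO2Me in DMF at 120 °C (Kolbe-Schmitt-type carboxylation, cold dilute HCl work-up) to 2,4-dihydroxy-6-propylbenzoic acid F1. Alkylation of the carboxylate with BnBr and KHCO3 in DMF gives benzyl 2,4-dihydroxy-6-propylbenzoate F2. DCC with catalytic DMAP then joins 21 to the C4' hydroxyl of F2, because the C2' hydroxyl is held in a hydrogen bond to the ester carbonyl and stays inert. The product is 23, which is isolated in this case and taken through the aqueous HCl stage of step 12.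

2. Step 4.
- Silylation of the unsubstituted ynolate on carbon may compete with silylation on oxygen.
- The ynolate may oligomerise or react with the benzonitrile that accompanies it.
- The volatile product may be lost on isolation.
- Fallback: it sets out from silyl chloride 7 and comes back to the route at ynolate 8, and from there at 9. The ynolate is made by oxidation instead of fragmentation. Acetylene is monolithiated with n-BuLi in THF at -78 °C to lithium acetylide F3. This is oxidised with LiOOtBu (from tBuOOH and LiN(SiMe3)2) between -78 and 0 °C under an acetylene atmosphere, giving 8 free of nitrile. Trapping with 7 as in step 4 gives 9.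

3. Step 12.
- Once the ketone is released in acid, its enol may lactonise onto the activated aryl ester and expel the ring B phenol.
- An under-buffered fluoride stage may cause acyl transfer.
- Fallback: it sets out from keto ester 19 and comes back to the route at target 25. It replaces the acid-labile ketal by one that leaves under neutral hydrogenolysis, so the depside never meets aqueous acid. Ketone 19 is condensed with 1,2-benzenedimethanol (camphorsulfonic acid cat., benzene, azeotropic removal of water) to methyl 2-(benzyloxy)-4-methoxy-6-[(3-propyl-1,5-dihydro-2,4-benzodioxepin-3-yl)methyl]benzoate F4. KOH in DMSO-H2O gives 2-(benzyloxy)-4-methoxy-6-[(3-propyl-1,5-dihydro-2,4-benzodioxepin-3-yl)methyl]benzoic acid F5. DCC and DMAP with 14 give the fully protected xylylene ketal depside F6. Bu4NF and AcOH give the desilylated xylylene ketal depside F7. H2 over 10% Pd/C in THF-MeOH then cleaves both benzyl groups and one benzylic C-O bond of the ketal, whose hemiketal collapses to the ketone of 25.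

Further compounds
F1 | step 5 | 2,4-dihydroxy-6-propylbenzoic acid | CCCc1cc(O)cc(O)c1C(=O)O
F2 | step 5 | benzyl 2,4-dihydroxy-6-propylbenzoate | CCCc1cc(O)cc(O)c1C(=O)OCc1ccccc1
F3 | step 4 | lithium acetylide | [Li]C#C
F4 | step 12 | methyl 2-(benzyloxy)-4-methoxy-6-[(3-propyl-1,5-dihydro-2,4-benzodioxepin-3-yl)methyl]benzoate | CCCC1(Cc2cc(OC)cc(OCc3ccccc3)c2C(=O)OC)OCc2ccccc2CO1
F5 | step 12 | 2-(benzyloxy)-4-methoxy-6-[(3-propyl-1,5-dihydro-2,4-benzodioxepin-3-yl)methyl]benzoic acid | CCCC1(Cc2cc(OC)cc(OCc3ccccc3)c2C(=O)O)OCc2ccccc2CO1
F6 | step 12 | fully protected xylylene ketal depside: benzyl 4-({2-(benzyloxy)-4-methoxy-6-[(3-propyl-1,5-dihydro-2,4-benzodioxepin-3-yl)methyl]benzoyl}oxy)-6-propyl-2-(triisopropylsilyloxy)benzoate | CCCC1(Cc2cc(OC)cc(OCc3ccccc3)c2C(=O)Oc2cc(O[Si](C(C)C)(C(C)C)C(C)C)c(C(=O)OCc3ccccc3)c(CCC)c2)OCc2ccccc2CO1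
F7 | step 12 | desilylated xylylene ketal depside: benzyl 4-({2-(benzyloxy)-4-methoxy-6-[(3-propyl-1,5-dihydro-2,4-benzodioxepin-3-yl)methyl]benzoyl}oxy)-2-hydroxy-6-propylbenzoate | CCCC1(Cc2cc(OC)cc(OCc3ccccc3)c2C(=O)Oc2cc(O)c(C(=O)OCc3ccccc3)c(CCC)c2)OCc2ccccc2CO1
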